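**Retrosynthetic overview**

1. The last disconnection is the depside ester between the ring A acid (phenol masked as a benzyl ether) and the ring B phenol (acid masked as a benzyl ester); one hydrogenolysis frees both.
2. The strategy rests on the pattern of ring A: the C1 carboxyl lies between C2 heptyl and C6 OH, with OMe at C4. This resorcinol monomethyl ether is cut at C5–C6, C3–C4 and C1–C6 into a carbomethoxy vinylketene (released from an unsaturated acid chloride) and methoxyethyne.
3. The acid chloride comes from di-tert-butyl 3-oxopentanedioate: Z-enol triflate, Negishi coupling with heptylzinc bromide (fixes the E alkene), acidolysis, and esterification of the saturated carboxyl only.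
4. Ring B (C1 carboxyl between C2 heptyl and C6 OMe, OH at C4) is cut at C1–C6 and C2–C3 into benzyl dec-2-ynoate and a 1,1-dimethoxy-3-silyloxybutadiene (Diels–Alder reaction, then aromatisation).
5. Rings A and B are each built from open-chain partners, ring A by electrocyclisation and ring B by cycloaddition, and are then joined.

Key step: step 8

Remark: the target has no stereocentre, so the only stereochemical elements of the route are alkene geometries of intermediates; the geometry of the acid chloride precursor is lost when the ketene forms.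

**Route**

Step 1
Reactants: 1 di-tert-butyl 3-oxopentanedioate
Product: 3 di-tert-butyl (Z)-3-{[(trifluoromethyl)sulfonyl]oxy}pent-2-enedioate, via sodium enolate 2 (not isolated)
Conditions: NaH (1.0 equiv), Et2O, 0 °C; then Tf2O, −78 → 0 °C
Reagents that add atoms: trifluoromethanesulfonic anhydride, O=S(=O)(OS(=O)(=O)C(F)(F)F)C(F)(F)F
Why: The chelated sodium Z-enolate of the β-keto ester is sulfonylated on oxygen, so the triflate should end up cis to the conjugated ester (enol triflate formation from a β-keto ester).

Step 2
Reactants: 4 1-bromoheptane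
Product: 5 heptylzinc bromide (THF solution, used as such)
Conditions: Zn dust (activated by BrCH2CH2Br and Me3SiCl), LiCl, THF, 50 °C
Reagents that add atoms: zinc, [Zn]
Why: Oxidative insertion of LiCl-activated zinc into the primary C–Br bond gives an alkylzinc halide that tolerates esters and acidic CH2 groups (preparation of an organozinc reagent for Negishi coupling).

Step 3
Reactants: 3 di-tert-butyl (Z)-3-{[(trifluoromethyl)sulfonyl]oxy}pent-2-enedioate; 5 heptylzinc bromide
Product: 6 di-tert-butyl (E)-3-heptylpent-2-enedioate
Conditions: Pd(PPh3)4 (5 mol %), THF, 20 → 45 °C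
Reagents that add atoms: none
Why: Negishi coupling of an alkylzinc halide with an enol triflate goes with retention, so heptyl should take the place of the triflate cis to the conjugated ester, and the non-basic zinc reagent should not enolise the glutaconate.

Step 4
Reactants: 6 di-tert-butyl (E)-3-heptylpent-2-enedioate
Product: 7 (E)-3-heptylpent-2-enedioic acid
Conditions: CF3CO2H, CH2Cl2, 0 → 20 °C
Reagents that add atoms: none
Why: Acidolysis of the tert-butyl esters frees both carboxyl groups without base, so the glutaconate is not enolised and the E geometry should be kept.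

Step 5
Reactants: 7 (E)-3-heptylpent-2-enedioic acid
Product: 8 (E)-3-heptyl-5-methoxy-5-oxopent-2-enoic acid
Conditions: MeOH, AcCl (0.1 equiv), 0 → 20 °C, stopped when 7 is consumed
Reagents that add atoms: methanol, CO
Why: Fischer esterification is much faster at the saturated CH2CO2H than at the β,β-disubstituted conjugated acid, as in the mono-esterification of itaconic acid, so the conjugated carboxyl should stay free.

Step 6
Reactants: 8 (E)-3-heptyl-5-methoxy-5-oxopent-2-enoic acid
Product: 9 methyl (E)-5-chloro-3-heptyl-5-oxopent-3-enoate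
Conditions: (COCl)2, DMF (cat.), CH2Cl2, 0 → 20 °C; volatiles removed, used crude
Reagents that add atoms: oxalyl chloride, O=C(Cl)C(Cl)=O
Why: Vilsmeier-type activation converts the acid into the acid chloride at or below room temperature without touching the methyl ester or the alkene.

Step 7
Reactants: 10 2-chloro-1,1-dimethoxyethane
Product: 12 methoxyethyne, via sodium methoxyethynide 11 (not isolated)
Conditions: NaNH2 (3 equiv), liq. NH3, −33 °C; NH3 evaporated; aq. NaCl, −70 → 20 °C; distilled into a cold trap
Reagents that add atoms: none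
Why: Twofold base-induced elimination (methanol, then hydrogen chloride) gives the sodium alkynide, and protonation releases the volatile alkoxyalkyne (classical preparation of methoxyethyne from chloroacetaldehyde dimethyl acetal).

Step 8
Reactants: 9 methyl (E)-5-chloro-3-heptyl-5-oxopent-3-enoate; 12 methoxyethyne
Product: 17 methyl 2-heptyl-6-hydroxy-4-methoxybenzoate, via vinylketene 13 (not isolated), via alkenylcyclobutenone 14 (not isolated), via dienylketene 15 (not isolated), via cyclohexadienone 16 (not isolated)
Conditions: 12 (4 equiv), Et3N (1.5 equiv), toluene, 0 °C, 9 added over 2 h in a closed vessel, then 20 °C; excess 12 vented; 80 °C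
Reagents that add atoms: none
Why: Proposed new method: Et3N removes a proton from the ester-activated CH2 of 9 and chloride leaves to give vinylketene 13, whose carbonyl carbon is attacked by the nucleophilic CH carbon of methoxyethyne while the oxygen-bearing alkyne carbon closes onto the ketene α-carbon, a [2+2] cycloaddition that gives cyclobutenone 14 and forms the C5–C6 and C3–C4 bonds. On warming, 14 should open by a four-electron electrocyclic reaction to dienylketene 15, which closes ring A by a six-electron disrotatory electrocyclisation between the ketene carbon and the ester-bearing terminus (C1–C6 bond), and cyclohexadienone 16 tautomerises to the phenol hydrogen-bonded to the ester. The closest known reactions are the Danheiser benzannulation of cyclobutenone-derived vinylketenes with alkoxyalkynes, the Et3N dehydrochlorination of unsaturated acid chlorides to vinylketenes, and the formation of 3-alkoxycyclobutenones from acid chlorides, Et3N and ethoxyethyne. No stereocentre is set, because the sp3 centres of 14 and 16 disappear on ring opening and tautomerisation and the C3=C4 geometry of 9 is erased in 13. The site of deprotonation rests on the much higher acidity of the CH2 next to the ester than of the heptyl CH2, and the orientation of the cycloaddition (OMe at C4, OH at C6) rests on the polarisation of the alkoxyalkyne. The cycloaddition must also outrun dimerisation of 13 and its closure through the ester oxygen to a 6-methoxypyranone, which slow addition of 9 to an excess of the alkyne is meant to secure.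

Step 9
Reactants: 17 methyl 2-heptyl-6-hydroxy-4-methoxybenzoate
Product: 18 methyl 2-(benzyloxy)-6-heptyl-4-methoxybenzoate
Conditions: BnBr, K2CO3, DMF, 60 °C
Reagents that add atoms: benzyl bromide, BrCc1ccccc1
Why: Williamson ether synthesis, in which the hydrogen-bonded phenol is alkylated in warm DMF while the hindered methyl ester is untouched.

Step 10
Reactants: 18 methyl 2-(benzyloxy)-6-heptyl-4-methoxybenzoate
Product: 20 2-(benzyloxy)-6-heptyl-4-methoxybenzoic acid, via potassium carboxylate 19 (not isolated)
Conditions: KOH, DMSO–H2O, 90 °C; then aq. HCl, 0 °C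
Reagents that add atoms: potassium hydroxide, [K+].[OH-]
Why: Saponification of the di-ortho-substituted benzoate needs hot KOH in aqueous DMSO, conditions to which the benzyl and methyl ethers are stable.

Step 11
Reactants: 21 non-1-yne; 22 benzyl chloroformate
Product: 24 benzyl dec-2-ynoate, via non-1-yn-1-yllithium 23 (not isolated)
Conditions: n-BuLi, THF, −78 °C; then added to 22, THF, −78 → 0 °C
Reagents that add atoms: none
Why: Deprotonation of the terminal alkyne and C-acylation of the lithium acetylide by the chloroformate (inverse addition) gives the alkynoate.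

Step 12
Reactants: 25 1,1-dimethoxyethene; 26 acetyl chloride
Product: 27 4,4-dimethoxybut-3-en-2-one
Conditions: 25 (2 equiv), Et2O, 0 → 20 °C
Reagents that add atoms: none
Why: C-acylation of the electron-rich ketene acetal by the acid chloride, the hydrogen chloride being taken up by a second equivalent of the ketene acetal as methyl acetate and chloromethane (acylation of ketene acetals).

Step 13
Reactants: 27 4,4-dimethoxybut-3-en-2-one
Product: 28 [(4,4-dimethoxybuta-1,3-dien-2-yl)oxy]trimethylsilane
Conditions: Me3SiCl, Et3N, ZnCl2 (cat.), Et2O, 20 → 35 °C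
Reagents that add atoms: chlorotrimethylsilane, C[Si](C)(C)Cl
Why: O-silylation of the enol of the methyl ketone gives the 2-silyloxy diene (silyl enol ether formation as used for 1-alkoxy-3-silyloxy dienes).

Step 14
Reactants: 24 benzyl dec-2-ynoate; 28 [(4,4-dimethoxybuta-1,3-dien-2-yl)oxy]trimethylsilane
Product: 31 benzyl 2-heptyl-4-hydroxy-6-methoxybenzoate, via cycloadduct 29 (not isolated), via aryl silyl ether 30 (not isolated)
Conditions: toluene, 120 °C (sealed); then 1 M HCl, THF, 20 °C
Reagents that add atoms: none
Why: Diels–Alder reaction in which the nucleophilic terminal CH2 of the ketene-acetal diene bonds to the β-carbon of the ynoate, followed by loss of methanol and desilylation, should place OMe next to the ester and OH para to it (resorcinol synthesis from 1,1-dialkoxy-3-silyloxy dienes and alkynoates).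

Step 15
Reactants: 20 2-(benzyloxy)-6-heptyl-4-methoxybenzoic acid; 31 benzyl 2-heptyl-4-hydroxy-6-methoxybenzoate
Product: 33 benzyl 4-{[2-(benzyloxy)-6-heptyl-4-methoxybenzoyl]oxy}-2-heptyl-6-methoxybenzoate, via mixed anhydride 32 (not isolated)
Conditions: (CF3CO)2O, toluene, 0 → 20 °C
Reagents that add atoms: none
Why: The electron-rich, di-ortho-substituted acid is activated as its mixed trifluoroacetic anhydride and acylates the unhindered phenol (trifluoroacetic anhydride depside esterification), the benzyl ester and ether being stable to the short exposure to trifluoroacetic acid.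

Step 16
Reactants: 33 benzyl 4-{[2-(benzyloxy)-6-heptyl-4-methoxybenzoyl]oxy}-2-heptyl-6-methoxybenzoate
Product: 34 4-[(2-heptyl-6-hydroxy-4-methoxybenzoyl)oxy]-2-heptyl-6-methoxybenzoic acid
Conditions: H2 (1 atm), 10% Pd/C, EtOAc, 20 °C
Reagents that add atoms: none
Why: Catalytic hydrogenolysis cleaves the benzyl ester and the benzyl ether, while the aryl ester and the methyl ethers are inert.

**Compound list**

1 | di-tert-butyl 3-oxopentanedioate | CC(C)(C)OC(=O)CC(=O)CC(=O)OC(C)(C)C | starting material
2 | sodium (Z)-1,5-di-tert-butoxy-1,5-dioxopent-2-en-3-olate | CC(C)(C)OC(=O)C/C([O-])=C/C(=O)OC(C)(C)C.[Na+] | intermediate (not isolated)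
3 | di-tert-butyl (Z)-3-{[(trifluoromethyl)sulfonyl]oxy}pent-2-enedioate | CC(C)(C)OC(=O)C/C(OS(=O)(=O)C(F)(F)F)=C/C(=O)OC(C)(C)C | intermediate
4 | 1-bromoheptane | CCCCCCCBr | starting material
5 | heptylzinc bromide | CCCCCCC[Zn]Br | intermediate
6 | di-tert-butyl (E)-3-heptylpent-2-enedioate | CC(C)(C)OC(=O)C/C(CCCCCCC)=C/C(=O)OC(C)(C)C | intermediate
7 | (E)-3-heptylpent-2-enedioic acid | OC(=O)C/C(CCCCCCC)=C/C(=O)O | intermediate
8 | (E)-3-heptyl-5-methoxy-5-oxopent-2-enoic acid | COC(=O)C/C(CCCCCCC)=C/C(=O)O | intermediate
9 | methyl (E)-5-chloro-3-heptyl-5-oxopent-3-enoate | COC(=O)C/C(CCCCCCC)=C/C(Cl)=O | intermediate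
10 | 2-chloro-1,1-dimethoxyethane (chloroacetaldehyde dimethyl acetal) | COC(CCl)OC | starting material
11 | sodium methoxyethynide | [Na+].[C-]#COC | intermediate (not isolated)
12 | methoxyethyne | COC#C | intermediate
13 | methyl (2E)-3-heptyl-5-oxopenta-2,4-dienoate (vinylketene) | COC(=O)/C=C(/C=C=O)CCCCCCC | intermediate (not isolated)
14 | methyl (E)-3-(2-methoxy-4-oxocyclobut-2-en-1-yl)dec-2-enoate (racemic) | COC(=O)/C=C(/C1C(=O)C=C1OC)CCCCCCC | intermediate (not isolated)
15 | methyl (2E,4E)-3-heptyl-5-methoxy-7-oxohepta-2,4,6-trienoate (dienylketene) | COC(=O)/C=C(CCCCCCC)/C=C(OC)\C=C=O | intermediate (not isolated)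
16 | methyl 2-heptyl-4-methoxy-6-oxocyclohexa-2,4-diene-1-carboxylate (racemic) | COC(=O)C1C(=O)C=C(OC)C=C1CCCCCCC | intermediate (not isolated)
17 | methyl 2-heptyl-6-hydroxy-4-methoxybenzoate | CCCCCCCc1cc(OC)cc(O)c1C(=O)OC | intermediate
18 | methyl 2-(benzyloxy)-6-heptyl-4-methoxybenzoate | CCCCCCCc1cc(OC)cc(OCc2ccccc2)c1C(=O)OC | intermediate
19 | potassium 2-(benzyloxy)-6-heptyl-4-methoxybenzoate | CCCCCCCc1cc(OC)cc(OCc2ccccc2)c1C(=O)[O-].[K+] | intermediate (not isolated)
20 | 2-(benzyloxy)-6-heptyl-4-methoxybenzoic acid | CCCCCCCc1cc(OC)cc(OCc2ccccc2)c1C(=O)O | intermediate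
21 | non-1-yne | CCCCCCCC#C | starting material
22 | benzyl chloroformate | O=C(Cl)OCc1ccccc1 | starting material
23 | non-1-yn-1-yllithium | [Li]C#CCCCCCCC | intermediate (not isolated)
24 | benzyl dec-2-ynoate | CCCCCCCC#CC(=O)OCc1ccccc1 | intermediate
25 | 1,1-dimethoxyethene | C=C(OC)OC | starting material
26 | acetyl chloride | CC(Cl)=O | starting material
27 | 4,4-dimethoxybut-3-en-2-one | CC(=O)C=C(OC)OC | intermediate
28 | [(4,4-dimethoxybuta-1,3-dien-2-yl)oxy]trimethylsilane | C=C(O[Si](C)(C)C)C=C(OC)OC | intermediate
29 | benzyl 2-heptyl-6,6-dimethoxy-4-[(trimethylsilyl)oxy]cyclohexa-1,4-diene-1-carboxylate | CCCCCCCC1=C(C(=O)OCc2ccccc2)C(OC)(OC)C=C(O[Si](C)(C)C)C1 | intermediate (not isolated)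
30 | benzyl 2-heptyl-6-methoxy-4-[(trimethylsilyl)oxy]benzoate | CCCCCCCc1cc(O[Si](C)(C)C)cc(OC)c1C(=O)OCc1ccccc1 | intermediate (not isolated)
31 | benzyl 2-heptyl-4-hydroxy-6-methoxybenzoate | CCCCCCCc1cc(O)cc(OC)c1C(=O)OCc1ccccc1 | intermediate
32 | 2-(benzyloxy)-6-heptyl-4-methoxybenzoic trifluoroacetic anhydride | CCCCCCCc1cc(OC)cc(OCc2ccccc2)c1C(=O)OC(=O)C(F)(F)F | intermediate (not isolated)
33 | benzyl 4-{[2-(benzyloxy)-6-heptyl-4-methoxybenzoyl]oxy}-2-heptyl-6-methoxybenzoate | CCCCCCCc1cc(OC)cc(OCc2ccccc2)c1C(=O)Oc1cc(CCCCCCC)c(C(=O)OCc2ccccc2)c(OC)c1 | intermediate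
34 | 4-[(2-heptyl-6-hydroxy-4-methoxybenzoyl)oxy]-2-heptyl-6-methoxybenzoic acid | CCCCCCCc1cc(OC)cc(O)c1C(=O)Oc1cc(CCCCCCC)c(C(=O)O)c(OC)c1 | target

**Summary**

Total step count: 16.
Longest linear sequence: 10 steps (steps 1, 3, 4, 5, 6, 8, 9, 10, 15, 16).

Steps most likely to fail:

Step 8. The ketene may dimerise or close through its ester oxygen before the alkyne adds, the amine may acylate instead of deprotonating, or the ring opening of the cyclobutenone may stall. The fallback uses known chemistry, sets out from heptylzinc bromide 5 and returns at 17. Commercial methyl 2,4,6-trihydroxybenzoate is methylated at its non-chelated 4-OH (MeI, K2CO3, acetone) to give methyl 2,6-dihydroxy-4-methoxybenzoate F1. One of the two equivalent phenols is then sulfonylated (Tf2O, pyridine, CH2Cl2, −20 °C) to give methyl 2-hydroxy-4-methoxy-6-{[(trifluoromethyl)sulfonyl]oxy}benzoate F2. Negishi coupling of F2 with 5 (Pd(PPh3)4, THF, 60 °C, one extra equivalent of 5 for the phenolic proton) should give 17, so ring A is bought as an arene and the heptyl group is attached by cross-coupling.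

Step 14. The β-alkyl alkynoate may add too slowly, so that thermal decomposition and silyl migration of the ketene-acetal diene win. The fallback sets out from 17 and returns at 33. Phenol 17 is demethylated (BBr3, CH2Cl2, −78 → 0 °C) to methyl 2-heptyl-4,6-dihydroxybenzoate F3, which is saponified (KOH, aqueous DMSO, 90 °C, cold acidification) to 2-heptyl-4,6-dihydroxybenzoic acid F4. The carboxylate alone is benzylated (BnBr, KHCO3, DMF, 20 °C) to benzyl 2-heptyl-4,6-dihydroxybenzoate F5. Acid 20 is joined to the non-chelated 4-OH of F5 under the conditions of step 15 to give benzyl 4-{[2-(benzyloxy)-6-heptyl-4-methoxybenzoyl]oxy}-2-heptyl-6-hydroxybenzoate F6, and methylation of the remaining chelated phenol (MeI, K2CO3, acetone, reflux) should give 33.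

Step 5. Discrimination between the two carboxyl groups may be incomplete, giving diester, and acid may shift the double bond, which would exchange the roles of the two carboxyls. The fallback differentiates them through the cyclic anhydride, sets out from 7 and returns at 17 through ketene 13. Diacid 7 is warmed in acetic anhydride (80 °C), which should isomerise the alkene and close 4-heptyl-2H-pyran-2,6(3H)-dione F7. Methanol at 20 °C should open F7 at the non-conjugated carbonyl to give (Z)-3-heptyl-5-methoxy-5-oxopent-2-enoic acid F8, and (COCl)2 with catalytic DMF gives methyl (Z)-5-chloro-3-heptyl-5-oxopent-3-enoate F9. Under the conditions of step 8, F9 should lose hydrogen chloride to the same vinylketene 13, since the geometry of this alkene is erased, and so lead to 17.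

**Further compounds**

F1 | step 8 | methyl 2,6-dihydroxy-4-methoxybenzoate | COC(=O)c1c(O)cc(OC)cc1O
F2 | step 8 | methyl 2-hydroxy-4-methoxy-6-{[(trifluoromethyl)sulfonyl]oxy}benzoate | COC(=O)c1c(O)cc(OC)cc1OS(=O)(=O)C(F)(F)F
F3 | step 14 | methyl 2-heptyl-4,6-dihydroxybenzoate | CCCCCCCc1cc(O)cc(O)c1C(=O)OC
F4 | step 14 | 2-heptyl-4,6-dihydroxybenzoic acid | CCCCCCCc1cc(O)cc(O)c1C(=O)O
F5 | step 14 | benzyl 2-heptyl-4,6-dihydroxybenzoate | CCCCCCCc1cc(O)cc(O)c1C(=O)OCc1ccccc1
F6 | step 14 | benzyl 4-{[2-(benzyloxy)-6-heptyl-4-methoxybenzoyl]oxy}-2-heptyl-6-hydroxybenzoate | CCCCCCCc1cc(OC)cc(OCc2ccccc2)c1C(=O)Oc1cc(CCCCCCC)c(C(=O)OCc2ccccc2)c(O)c1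
F7 | step 5 | 4-heptyl-2H-pyran-2,6(3H)-dione | CCCCCCCC1=CC(=O)OC(=O)C1
F8 | step 5 | (Z)-3-heptyl-5-methoxy-5-oxopent-2-enoic acid | COC(=O)C/C(CCCCCCC)=C\C(=O)O
F9 | step 5 | methyl (Z)-5-chloro-3-heptyl-5-oxopent-3-enoate | COC(=O)C/C(CCCCCCC)=C\C(Cl)=O
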